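**Strategy.** The pyranone ring (ring C) is closed last by making the aryl ether bond O1–C8a at an unfunctionalized C8a–H. The step exploits the guaiacol unit of ring A (free C5–OH beside C6–OMe, with C8a meta to that hydroxyl and ortho to the C4 acyl group). PhI(OAc)2 in methanol dearomatizes ring A to an ortho-quinone monoketal in which C8a is the β-carbon of a doubly activated enone; the C2 hydroxyl adds there, and loss of methanol restores the arene, all in one operation. The precursor is the open-chain (S)-β-hydroxy ketone, available in two steps by a catalytic enantioselective Mukaiyama aldol addition of bis-silylated 2'-hydroxy-3',4'-dimethoxyacetophenone to veratraldehyde.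

Key step: step 3

Assumption: the (S,S) enantiomer of the bisphosphoramide catalyst (two N,N'-dimethyl-1,1'-binaphthyl-2,2'-diamine phosphoramide units joined by an N,N'-dimethylpentane-1,5-diamine linker) is taken to direct the enol ether to the Si face of the aryl aldehyde, which gives S at the carbinol carbon. This sense is recalled rather than certain; it is to be checked on the first batch by MTPA ester analysis of the aldol product, and the (R,R) catalyst would be used instead if it proved opposite.

Numbering: flavanone numbering (O1, C2–C4, C4a, C5–C8, C8a; ring A the fused benzene ring, ring C the pyranone) is used for the target and for the corresponding atoms of its precursors.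

**Step 1**
Reactants: 1 1-(2-hydroxy-3,4-dimethoxyphenyl)ethan-1-one (2'-hydroxy-3',4'-dimethoxyacetophenone)
Product: 2 [1-(3,4-dimethoxy-2-trimethylsilyloxyphenyl)ethenyl]oxy-trimethylsilane (aryl silyl ether and silyl enol ether in one compound)
Conditions: TMSOTf (2.3 equiv), Et3N (3 equiv), CH2Cl2, 0 °C → rt; pentane trituration, filtration, used without chromatography
Reagents that add atoms: trimethylsilyl trifluoromethanesulfonate, C[Si](C)(C)OS(=O)(=O)C(F)(F)F
Why: Soft enolization with TMSOTf/Et3N should silylate first the chelated phenol and then the methyl ketone enol (silyl enol ether formation), so one operation masks the acidic OH and supplies the Mukaiyama donor; no stereocenter is involved.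

**Step 2**
Reactants: 2 [1-(3,4-dimethoxy-2-trimethylsilyloxyphenyl)ethenyl]oxy-trimethylsilane; 3 3,4-dimethoxybenzaldehyde (veratraldehyde)
Product: 5 (S)-3-(3,4-dimethoxyphenyl)-3-hydroxy-1-(2-hydroxy-3,4-dimethoxyphenyl)propan-1-one, via trichlorosilyl aldolate 4 (not isolated)
Conditions: SiCl4 (1.1 equiv), (S,S)-bisphosphoramide (5 mol %), i-Pr2NEt (10 mol %), CH2Cl2, −78 °C; then aq. KF/KH2PO4, 0 °C → rt
Reagents that add atoms: none
Why: A chiral phosphoramide-bound trichlorosilyl cation generated from SiCl4 should activate the aldehyde, and the silyl enol ether should add to its Si face through an open transition state (catalytic enantioselective Mukaiyama aldol addition), setting the carbinol center as S, while the near-neutral fluoride work-up cleaves the O–SiCl3 and aryl O–SiMe3 bonds without dehydrating the electron-rich benzylic aldol.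

**Step 3**
Reactants: 5 (S)-3-(3,4-dimethoxyphenyl)-3-hydroxy-1-(2-hydroxy-3,4-dimethoxyphenyl)propan-1-one
Product: 8 (2S)-2-(3,4-dimethoxyphenyl)-5-hydroxy-6,7-dimethoxy-2,3-dihydro-4H-chromen-4-one, via ortho-quinone monoketal 6 (not isolated), via oxa-Michael adduct 7 (not isolated)
Conditions: PhI(OAc)2 (1.0 equiv, slow addition), MeOH (10 equiv), CH2Cl2 (0.02 M), −20 → 0 °C; then pyridinium p-toluenesulfonate (10 mol %), 0 °C → rt
Reagents that add atoms: methanol, CO (supplies the second ketal methoxy group of 6; one of the two is lost again from 7, so the C6 methoxy group of 8 may stem from 5 or from methanol)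
Why: Proposed new method: PhI(OAc)2 should oxidize the free phenol of the guaiacol unit and methanol should add at the methoxy-bearing ortho carbon to give the 6,6-dimethoxycyclohexa-2,4-dienone 6, whose CH next to the acyl-bearing carbon (the future C8a) is the β-carbon of an enone activated by both the ring carbonyl and the side-chain ketone; the C2 hydroxyl adds to it, and acid-assisted loss of one ketal methoxy group together with the C8a proton (an arenium-type elimination from enolized 7) restores ring A with the new O1–C8a bond. The closest known reaction types are the conjugate addition of indoles and related carbon nucleophiles to masked ortho-benzoquinones with aromatizing loss of methanol, the cyclization of hydroxyalkyl benzoquinones to chromanols, and the oxa-Michael closure of β'-hydroxy enones to pyran-4-ones; a tethered alcohol has not been shown as the nucleophile in this dearomatization–rearomatization manifold. Ring C closes in a 6-endo-trig mode. No stereocenter of the target is created: C2 comes unchanged from 5 because its C–O bond is never broken, and the transient sp3 center at C8a of 7 is uncontrolled and erased on aromatization. The step needs site selectivity for C8a over C7 and over addition of methanol, and chemoselectivity for the phenol over the veratryl ring and the carbinol; the C4–C3–C2 tether can reach only C8a through a six-membered transition state, reversible methanol adducts should drain into the entropically favored ring closure, and only the phenol is oxidized by trivalent iodine at low temperature. One equivalent of oxidant is consumed before the acid is added so that the product, itself a guaiacol, is not oxidized further.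

**Compound list**
1 | 1-(2-hydroxy-3,4-dimethoxyphenyl)ethan-1-one | CC(=O)c1ccc(OC)c(OC)c1O | starting material
2 | [1-(3,4-dimethoxy-2-trimethylsilyloxyphenyl)ethenyl]oxy-trimethylsilane | COc1ccc(C(=C)O[Si](C)(C)C)c(O[Si](C)(C)C)c1OC | intermediate
3 | 3,4-dimethoxybenzaldehyde | COc1ccc(C=O)cc1OC | starting material
4 | (S)-3-(3,4-dimethoxyphenyl)-1-[3,4-dimethoxy-2-(trimethylsilyloxy)phenyl]-3-(trichlorosilyloxy)propan-1-one; not isolated | COc1ccc([C@H](CC(=O)c2ccc(OC)c(OC)c2O[Si](C)(C)C)O[Si](Cl)(Cl)Cl)cc1OC | intermediate
5 | (S)-3-(3,4-dimethoxyphenyl)-3-hydroxy-1-(2-hydroxy-3,4-dimethoxyphenyl)propan-1-one | COc1ccc([C@H](CC(=O)c2ccc(OC)c(OC)c2O)O)cc1OC | intermediate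
6 | (S)-2-[3-(3,4-dimethoxyphenyl)-3-hydroxypropanoyl]-5,6,6-trimethoxycyclohexa-2,4-dien-1-one; not isolated | COc1ccc([C@H](CC(=O)C2=CC=C(OC)C(OC)(OC)C2=O)O)cc1OC | intermediate
7 | (2S,8aRS)-2-(3,4-dimethoxyphenyl)-5-hydroxy-6,6,7-trimethoxy-2,3,6,8a-tetrahydro-4H-chromen-4-one (enol form, C8a not controlled); not isolated | COc1ccc([C@@H]2CC(=O)C3=C(O)C(OC)(OC)C(OC)=CC3O2)cc1OC | intermediate
8 | (2S)-2-(3,4-dimethoxyphenyl)-5-hydroxy-6,7-dimethoxy-2,3-dihydro-4H-chromen-4-one | COc1ccc([C@@H]2CC(=O)c3c(cc(OC)c(OC)c3O)O2)cc1OC | target

**Step count and risks**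
Total steps: 3. Longest linear sequence: 3 steps (1 → 2 → 5 → 8).

Steps most likely to fail:

1. Step 3. Methanol may be delivered para to the phenol instead of to the methoxy-bearing ortho carbon. Methanol may also add to the dienone faster than the tethered hydroxyl, the dienone may dimerize by Diels–Alder reaction, or the product may be oxidized a second time. The fallback uses known chemistry, sets out from veratraldehyde 3 and comes back at target 8, closing ring C at O1–C2 instead. Claisen–Schmidt condensation of 3 with purchased 1-(2-hydroxy-4,5,6-trimethoxyphenyl)ethan-1-one F1 (KOH, EtOH, rt) should give (E)-3-(3,4-dimethoxyphenyl)-1-(2-hydroxy-4,5,6-trimethoxyphenyl)prop-2-en-1-one F2. Enantioselective intramolecular oxa-Michael addition of the phenol under a cinchona-derived bifunctional thiourea (quinine or quinidine series chosen for the S product) should give (S)-2-(3,4-dimethoxyphenyl)-5,6,7-trimethoxychroman-4-one F3; selectivity with unactivated 2'-hydroxychalcones is typically moderate, so enrichment by crystallization is planned. BCl3 (CH2Cl2, −78 → 0 °C) should then cleave only the C5 methyl ether, which is chelated to the C4 carbonyl, to give 8.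

2. Step 2. Enantioselectivity may erode through an uncatalyzed SiCl4 pathway or the facial sense may be opposite to that assumed, and the electron-rich benzylic aldol may dehydrate to the chalcone during quench or chromatography. The fallback sets out from 1 and 3 and comes back at 5, setting the C–O stereocenter by conjugate borylation instead of aldol addition. Claisen–Schmidt condensation of 1 with 3 (KOH, EtOH, rt) should give (E)-3-(3,4-dimethoxyphenyl)-1-(2-hydroxy-3,4-dimethoxyphenyl)prop-2-en-1-one F4. Copper-catalyzed enantioselective β-borylation (bis(pinacolato)diboron, CuCl, NaOtBu, 1-[2-(diphenylphosphino)ferrocenyl]ethyldicyclohexylphosphine of the enantiomeric series that gives the S boronate, MeOH, THF, rt) should give (S)-3-(3,4-dimethoxyphenyl)-1-(2-hydroxy-3,4-dimethoxyphenyl)-3-(4,4,5,5-tetramethyl-1,3,2-dioxaborolan-2-yl)propan-1-one F5. Oxidation of the C–B bond with retention (NaBO3·4H2O, THF–H2O, rt) should give 5.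

3. Step 1. The aryl O–SiMe3 group may be lost by adventitious hydrolysis, or enol silylation may stay incomplete, so that the aldol donor reaches step 2 impure. The fallback sets out from 1 and comes back at 5, replacing the traceless bis-silylation by a discrete, robust phenol protection. TBSCl and imidazole (DMF, rt) should give 1-[2-(tert-butyldimethylsilyloxy)-3,4-dimethoxyphenyl]ethan-1-one F6. Kinetic enolization and trapping (LiN(SiMe3)2, Me3SiCl, THF, −78 °C) should give tert-butyl-[2,3-dimethoxy-6-(1-trimethylsilyloxyethenyl)phenoxy]dimethylsilane F7. The aldol addition to 3 under the conditions of step 2 should give (S)-1-[2-(tert-butyldimethylsilyloxy)-3,4-dimethoxyphenyl]-3-(3,4-dimethoxyphenyl)-3-hydroxypropan-1-one F8. HF·pyridine (THF, 0 °C) should then free the phenol to give 5.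

**Further compounds**
F1 | step 3 | 1-(2-hydroxy-4,5,6-trimethoxyphenyl)ethan-1-one | CC(=O)c1c(O)cc(OC)c(OC)c1OC
F2 | step 3 | (E)-3-(3,4-dimethoxyphenyl)-1-(2-hydroxy-4,5,6-trimethoxyphenyl)prop-2-en-1-one | COc1ccc(/C=C/C(=O)c2c(O)cc(OC)c(OC)c2OC)cc1OC
F3 | step 3 | (S)-2-(3,4-dimethoxyphenyl)-5,6,7-trimethoxychroman-4-one | COc1ccc([C@@H]2CC(=O)c3c(cc(OC)c(OC)c3OC)O2)cc1OC
F4 | step 2 | (E)-3-(3,4-dimethoxyphenyl)-1-(2-hydroxy-3,4-dimethoxyphenyl)prop-2-en-1-one | COc1ccc(/C=C/C(=O)c2ccc(OC)c(OC)c2O)cc1OC
F5 | step 2 | (S)-3-(3,4-dimethoxyphenyl)-1-(2-hydroxy-3,4-dimethoxyphenyl)-3-(4,4,5,5-tetramethyl-1,3,2-dioxaborolan-2-yl)propan-1-one | COc1ccc([C@H](CC(=O)c2ccc(OC)c(OC)c2O)B2OC(C)(C)C(C)(C)O2)cc1OC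
F6 | step 1 | 1-[2-(tert-butyldimethylsilyloxy)-3,4-dimethoxyphenyl]ethan-1-one | CC(=O)c1ccc(OC)c(OC)c1O[Si](C)(C)C(C)(C)C
F7 | step 1 | tert-butyl-[2,3-dimethoxy-6-(1-trimethylsilyloxyethenyl)phenoxy]dimethylsilane | C=C(O[Si](C)(C)C)c1ccc(OC)c(OC)c1O[Si](C)(C)C(C)(C)C
F8 | step 1 | (S)-1-[2-(tert-butyldimethylsilyloxy)-3,4-dimethoxyphenyl]-3-(3,4-dimethoxyphenyl)-3-hydroxypropan-1-one | COc1ccc([C@H](CC(=O)c2ccc(OC)c(OC)c2O[Si](C)(C)C(C)(C)C)O)cc1OC
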